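**Retrosynthetic overview**
1. Target 22 ← 21 (cleavage of two MOM ethers) ← 20 (O-prenylation at the 3-OH) ← 19 (fluoride cleavage of the 3-O-CH2CH2SiMe3 ether).
2. Feature: in ring C, C3 is a single carbon bearing only oxygen, set between the C4 carbonyl and the aryl-bearing C2, so it is brought in as an alkoxymethylene phosphorane. Disconnections C3–C4 and C2=C3: ylide 17 is acylated by silyl ester 15 (carboxyl carbon on C4a = C4) and then olefinates the 4-prenyloxybenzoyl ester on the C8a oxygen (future O1; its carbonyl carbon = C2).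
3. 15 ← salicylaldehyde 8 + acid 12 (esterification, aldehyde oxidation, silylation); 12 ← methyl 4-hydroxybenzoate 9 + prenyl bromide 10.
4. 8 ← 2,4,6-trihydroxybenzaldehyde 1: Dakin oxidation installs the future C8 oxygen, methylation fixes 8-OMe, and phenol-directed ortho-formylation returns the future C4 carbon next to the future O1.
5. Rings A and B are bought; ring C is the only ring formed (step 12).

Key step: step 12

Remark: prenyl = 3-methylbut-2-en-1-yl, MOM = methoxymethyl, TBS = tert-butyldimethylsilyl; the target has no stereocentre, so no step needs stereocontrol. Methyl 4-hydroxybenzoate is used as the ring B starting material in place of the free acid.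

**Step 1**
Reactants: 1 2,4,6-trihydroxybenzaldehyde
Product: 2 2-hydroxy-4,6-bis(methoxymethoxy)benzaldehyde
Conditions: MOMCl (2.1 equiv), iPr2NEt, CH2Cl2, 0 °C→rt
Reagents that add atoms: chloromethyl methyl ether (MOMCl), COCCl
Why: Williamson-type O-alkylation should take the 4-OH and one of the two equivalent ortho OH groups, while the last OH stays hydrogen-bonded to the formyl oxygen and is left free with two equivalents of MOMCl.

**Step 2**
Reactants: 2 2-hydroxy-4,6-bis(methoxymethoxy)benzaldehyde
Product: 3 2-(benzyloxy)-4,6-bis(methoxymethoxy)benzaldehyde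
Conditions: BnBr, K2CO3, DMF, 60 °C
Reagents that add atoms: benzyl bromide, BrCc1ccccc1
Why: Williamson etherification of the chelated phenol under carbonate/DMF conditions marks the future O1 with a benzyl group that is orthogonal to the MOM ethers.

**Step 3**
Reactants: 3 2-(benzyloxy)-4,6-bis(methoxymethoxy)benzaldehyde
Product: 5 2-(benzyloxy)-4,6-bis(methoxymethoxy)phenol, via aryl formate 4 (not isolated)
Conditions: mCPBA, NaHCO3, CH2Cl2, 0 °C→rt; aq. Na2S2O3 wash; K2CO3 (cat.), MeOH, rt, Ar
Reagents that add atoms: meta-chloroperoxybenzoic acid (mCPBA), OOC(=O)c1cccc(Cl)c1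
Why: In this Dakin-type Baeyer–Villiger oxidation the electron-rich trialkoxyaryl group migrates in the Criegee intermediate to give formate 4, which mild methanolysis cleaves to the phenol that carries the future C8 oxygen.

**Step 4**
Reactants: 5 2-(benzyloxy)-4,6-bis(methoxymethoxy)phenol
Product: 6 1-(benzyloxy)-2-methoxy-3,5-bis(methoxymethoxy)benzene
Conditions: MeI, K2CO3, DMF, rt
Reagents that add atoms: iodomethane, CI
Why: Williamson O-methylation of the flanked phenoxide with the small electrophile MeI sets the 8-methoxy group and removes the air-sensitive free phenol.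

**Step 5**
Reactants: 6 1-(benzyloxy)-2-methoxy-3,5-bis(methoxymethoxy)benzene
Product: 7 2-methoxy-3,5-bis(methoxymethoxy)phenol
Conditions: H2 (1 atm), 10% Pd/C, EtOAc, rt
Reagents that add atoms: none
Why: Hydrogenolysis of the benzyl aryl ether leaves methyl and MOM ethers untouched and frees the one phenol that becomes O1.

**Step 6**
Reactants: 7 2-methoxy-3,5-bis(methoxymethoxy)phenol
Product: 8 2-hydroxy-3-methoxy-4,6-bis(methoxymethoxy)benzaldehyde
Conditions: MgCl2, Et3N, (CH2O)n, MeCN, 80 °C; aq. NH4Cl work-up
Reagents that add atoms: paraformaldehyde (formaldehyde), C=O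
Why: In the magnesium phenoxide-directed ortho-formylation (Casnati–Skattebøl) the aryloxymagnesium chloride delivers formaldehyde through a chelate only to the single free ortho position and a second formaldehyde oxidises the hydroxymethyl intermediate by hydride transfer, so the carbon cannot enter between the two MOM ethers.

**Step 7**
Reactants: 9 methyl 4-hydroxybenzoate; 10 prenyl bromide (1-bromo-3-methylbut-2-ene)
Product: 11 methyl 4-(prenyloxy)benzoate
Conditions: K2CO3, acetone, reflux
Reagents that add atoms: none
Why: Williamson etherification of the acidic para-hydroxy ester with a primary allylic bromide proceeds by direct SN2 displacement at oxygen.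

**Step 8**
Reactants: 11 methyl 4-(prenyloxy)benzoate
Product: 12 4-(prenyloxy)benzoic acid
Conditions: LiOH, THF/MeOH/H2O, 40 °C; then 1 M HCl, 0 °C, to pH 3
Reagents that add atoms: lithium hydroxide, [Li+].[OH-]
Why: Saponification of the methyl ester leaves the prenyl ether intact, and the brief cold acidification only protonates the carboxylate.

**Step 9**
Reactants: 8 2-hydroxy-3-methoxy-4,6-bis(methoxymethoxy)benzaldehyde; 12 4-(prenyloxy)benzoic acid
Product: 13 2-formyl-6-methoxy-3,5-bis(methoxymethoxy)phenyl 4-(prenyloxy)benzoate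
Conditions: DCC, DMAP (cat.), CH2Cl2, 0 °C→rt
Reagents that add atoms: none
Why: Steglich esterification acylates the only hydroxyl through the DMAP-activated O-acylisourea without forming HCl, so MOM and prenyl groups are safe and the aroyl group sits on the oxygen that becomes O1.

**Step 10**
Reactants: 13 2-formyl-6-methoxy-3,5-bis(methoxymethoxy)phenyl 4-(prenyloxy)benzoate
Product: 14 3-methoxy-4,6-bis(methoxymethoxy)-2-{[4-(prenyloxy)benzoyl]oxy}benzoic acid
Conditions: NaClO2, NaH2PO4, 2-methyl-2-butene (large excess), t-BuOH/THF/H2O, 0 °C→rt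
Reagents that add atoms: sodium chlorite, [Na+].[O-]Cl=O
Why: Pinnick (Lindgren) oxidation converts the aldehyde to the acid at pH 3–4, where aryl ester and MOM ethers are stable, and the excess scavenger alkene removes hypochlorous acid before it can reach the prenyl group; oxidising after acylation avoids a free, decarboxylation-prone polyalkoxysalicylic acid.

**Step 11**
Reactants: 14 3-methoxy-4,6-bis(methoxymethoxy)-2-{[4-(prenyloxy)benzoyl]oxy}benzoic acid
Product: 15 tert-butyldimethylsilyl 3-methoxy-4,6-bis(methoxymethoxy)-2-{[4-(prenyloxy)benzoyl]oxy}benzoate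
Conditions: TBSCl, Et3N, CH2Cl2, 0 °C→rt; filtration from the ammonium salt, used directly
Reagents that add atoms: tert-butyldimethylsilyl chloride (TBSCl), CC(C)(C)[Si](C)(C)Cl
Why: O-silylation of the carboxylate, the only acidic site, gives the handleable but activated silyl ester needed for the ylide acylation.

**Step 12**
Reactants: 15 tert-butyldimethylsilyl 3-methoxy-4,6-bis(methoxymethoxy)-2-{[4-(prenyloxy)benzoyl]oxy}benzoate; 16 {[2-(trimethylsilyl)ethoxy]methyl}triphenylphosphonium chloride
Product: 19 8-methoxy-5,7-bis(methoxymethoxy)-2-[4-(prenyloxy)phenyl]-3-[2-(trimethylsilyl)ethoxy]-4H-chromen-4-one, via alkoxymethylene ylide 17 (not isolated), via acyl ylide 18 (not isolated)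
Conditions: 16 (1.3 equiv), NaN(SiMe3)2 (1.25 equiv), THF, −78→0 °C; slow addition to 15, THF, −78 °C→rt; then PhMe, 110 °C
Reagents that add atoms: none
Why: Proposed new method: ylide 17 is expected to add through carbon to the silyl ester carbonyl of 15, and the expelled silanolate should take the acidic proton of the β-keto phosphonium ion to give acyl ylide 18 and the silanol (C3–C4 bond), in the way esters and thioesters acylate ylides with their own leaving group as the base. On heating, the ylide carbon of 18 adds to the carbonyl of the neighbouring aroyl ester, the betaine closes to an oxaphosphetane and Ph3P=O is lost, which makes the C2=C3 double bond and closes ring C (O1–C2–C3–C4–C4a–C8a) in a 6-exo-trig attack. The closest known reaction type is the chromone and flavone synthesis from silyl esters of O-acyl- or O-aroylsalicylic acids and (trimethylsilyl)methylenetriphenylphosphorane, an ylide acylation followed by intramolecular Wittig olefination of an aryl ester; new are the α-alkoxy group on the ylide carbon, which leads to a tetrasubstituted C2=C3 bond, and the doubly ortho-substituted benzoate. No stereocentre is formed. The step needs chemoselectivity for the silyl ester in the first acylation and for olefination afterwards: the aroyl carbonyl is deactivated by its para-alkoxy donor and shielded by the two ortho substituents of the aryloxy group, the ylide is added slowly at −78 °C so that it is never in excess, and the alkoxy donor should raise the nucleophilicity of 18 for the six-membered ring closure, in which even loss of phenoxide from the betaine only gives a zwitterion that can re-close to the same oxaphosphetane. The methoxy group ends at C8 because only the oxygen next to it carries the aroyl group.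

**Step 13**
Reactants: 19 8-methoxy-5,7-bis(methoxymethoxy)-2-[4-(prenyloxy)phenyl]-3-[2-(trimethylsilyl)ethoxy]-4H-chromen-4-one
Product: 20 3-hydroxy-8-methoxy-5,7-bis(methoxymethoxy)-2-[4-(prenyloxy)phenyl]-4H-chromen-4-one
Conditions: Bu4NF, THF, 50 °C; then AcOH
Reagents that add atoms: none
Why: Fluoride attacks silicon and the 2-silylethyl group fragments to ethene and Me3SiF with loss of the stabilised flavonolate, the known fluoride-induced β-elimination of 2-(trimethylsilyl)ethyl ethers of phenols, to which MOM and prenyl ethers are inert.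

**Step 14**
Reactants: 20 3-hydroxy-8-methoxy-5,7-bis(methoxymethoxy)-2-[4-(prenyloxy)phenyl]-4H-chromen-4-one; 10 prenyl bromide (1-bromo-3-methylbut-2-ene)
Product: 21 8-methoxy-5,7-bis(methoxymethoxy)-3-(prenyloxy)-2-[4-(prenyloxy)phenyl]-4H-chromen-4-one
Conditions: K2CO3, acetone, reflux
Reagents that add atoms: none
Why: Williamson O-alkylation of the flavonol 3-OH, the only free hydroxyl, gives the enol prenyl ether; C-alkylation is not available because C2 is fully substituted.

**Step 15**
Reactants: 21 8-methoxy-5,7-bis(methoxymethoxy)-3-(prenyloxy)-2-[4-(prenyloxy)phenyl]-4H-chromen-4-one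
Product: 22 5,7-dihydroxy-8-methoxy-3-(prenyloxy)-2-[4-(prenyloxy)phenyl]-4H-chromen-4-one (5,7-dihydroxy-8-methoxy-3,4'-diprenyloxyflavone)
Conditions: HCl (ca. 0.5 M, from AcCl) in MeOH/THF, 0 °C→rt, monitored and quenched with NaHCO3
Reagents that add atoms: none
Why: Acid-catalysed acetal methanolysis releases both MOM groups as dimethoxymethane, the 5-O-MOM being assisted by the peri carbonyl, under conditions expected to be too mild to ionise the two allylic ethers.

**Compound list**
1 | 2,4,6-trihydroxybenzaldehyde | O=Cc1c(O)cc(O)cc1O | starting material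
2 | 2-hydroxy-4,6-bis(methoxymethoxy)benzaldehyde | O=Cc1c(O)cc(OCOC)cc1OCOC | intermediate
3 | 2-(benzyloxy)-4,6-bis(methoxymethoxy)benzaldehyde | O=Cc1c(OCc2ccccc2)cc(OCOC)cc1OCOC | intermediate
4 | 2-(benzyloxy)-4,6-bis(methoxymethoxy)phenyl formate | O=COc1c(OCc2ccccc2)cc(OCOC)cc1OCOC | intermediate
5 | 2-(benzyloxy)-4,6-bis(methoxymethoxy)phenol | Oc1c(OCc2ccccc2)cc(OCOC)cc1OCOC | intermediate
6 | 1-(benzyloxy)-2-methoxy-3,5-bis(methoxymethoxy)benzene | COc1c(OCc2ccccc2)cc(OCOC)cc1OCOC | intermediate
7 | 2-methoxy-3,5-bis(methoxymethoxy)phenol | COc1c(O)cc(OCOC)cc1OCOC | intermediate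
8 | 2-hydroxy-3-methoxy-4,6-bis(methoxymethoxy)benzaldehyde | O=Cc1c(O)c(OC)c(OCOC)cc1OCOC | intermediate
9 | methyl 4-hydroxybenzoate | COC(=O)c1ccc(O)cc1 | starting material
10 | prenyl bromide (1-bromo-3-methylbut-2-ene) | CC(C)=CCBr | starting material
11 | methyl 4-(prenyloxy)benzoate | COC(=O)c1ccc(OCC=C(C)C)cc1 | intermediate
12 | 4-(prenyloxy)benzoic acid | OC(=O)c1ccc(OCC=C(C)C)cc1 | intermediate
13 | 2-formyl-6-methoxy-3,5-bis(methoxymethoxy)phenyl 4-(prenyloxy)benzoate | O=Cc1c(OCOC)cc(OCOC)c(OC)c1OC(=O)c1ccc(OCC=C(C)C)cc1 | intermediate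
14 | 3-methoxy-4,6-bis(methoxymethoxy)-2-{[4-(prenyloxy)benzoyl]oxy}benzoic acid | OC(=O)c1c(OCOC)cc(OCOC)c(OC)c1OC(=O)c1ccc(OCC=C(C)C)cc1 | intermediate
15 | tert-butyldimethylsilyl 3-methoxy-4,6-bis(methoxymethoxy)-2-{[4-(prenyloxy)benzoyl]oxy}benzoate | CC(C)(C)[Si](C)(C)OC(=O)c1c(OCOC)cc(OCOC)c(OC)c1OC(=O)c1ccc(OCC=C(C)C)cc1 | intermediate
16 | {[2-(trimethylsilyl)ethoxy]methyl}triphenylphosphonium chloride | C[Si](C)(C)CCOC[P+](c1ccccc1)(c1ccccc1)c1ccccc1.[Cl-] | starting material
17 | {[2-(trimethylsilyl)ethoxy]methylene}triphenylphosphorane | C[Si](C)(C)CCOC=P(c1ccccc1)(c1ccccc1)c1ccccc1 | intermediate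
18 | 2-{2-[2-(trimethylsilyl)ethoxy]-2-(triphenylphosphoranylidene)acetyl}-6-methoxy-3,5-bis(methoxymethoxy)phenyl 4-(prenyloxy)benzoate | C[Si](C)(C)CCOC(C(=O)c1c(OCOC)cc(OCOC)c(OC)c1OC(=O)c1ccc(OCC=C(C)C)cc1)=P(c1ccccc1)(c1ccccc1)c1ccccc1 | intermediate
19 | 8-methoxy-5,7-bis(methoxymethoxy)-2-[4-(prenyloxy)phenyl]-3-[2-(trimethylsilyl)ethoxy]-4H-chromen-4-one | COCOc1cc(OCOC)c2c(=O)c(OCC[Si](C)(C)C)c(-c3ccc(OCC=C(C)C)cc3)oc2c1OC | intermediate
20 | 3-hydroxy-8-methoxy-5,7-bis(methoxymethoxy)-2-[4-(prenyloxy)phenyl]-4H-chromen-4-one | COCOc1cc(OCOC)c2c(=O)c(O)c(-c3ccc(OCC=C(C)C)cc3)oc2c1OC | intermediate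
21 | 8-methoxy-5,7-bis(methoxymethoxy)-3-(prenyloxy)-2-[4-(prenyloxy)phenyl]-4H-chromen-4-one | COCOc1cc(OCOC)c2c(=O)c(OCC=C(C)C)c(-c3ccc(OCC=C(C)C)cc3)oc2c1OC | intermediate
22 | 5,7-dihydroxy-8-methoxy-3,4'-diprenyloxyflavone | COc1c(O)cc(O)c2c(=O)c(OCC=C(C)C)c(-c3ccc(OCC=C(C)C)cc3)oc12 | target

**Step count**
Total steps: 15. Longest linear sequence: 13 steps (1 → 22 through steps 1–6 and 9–15); the ring B branch (steps 7–8) joins at step 9.

**Steps most likely to fail**

1. Step 12. The bulky ylide may add to the aroyl ester carbonyl instead of the doubly ortho-flanked silyl ester, which transfers the ring B acyl group to the ylide and frees the phenoxide. Alternatively the tetrasubstituted α-alkoxy acyl ylide may olefinate the ester too slowly and decompose on heating. Fallback with known chemistry, from 15 back to 20: 15 is treated with (trimethylsilyl)methylenetriphenylphosphorane in THF at reflux, the established acylation and intramolecular Wittig sequence. It should give the 3-unsubstituted flavone 8-methoxy-5,7-bis(methoxymethoxy)-2-[4-(prenyloxy)phenyl]-4H-chromen-4-one F1. C3 of F1 is then lithiated with LiN(iPr)2 in THF at −78 °C and trapped with B(OMe)3 to give dimethyl {8-methoxy-5,7-bis(methoxymethoxy)-4-oxo-2-[4-(prenyloxy)phenyl]-4H-chromen-3-yl}boronate F2. Oxidation of F2 with H2O2/AcOH at 0 °C gives flavonol 20, and the route continues with step 14.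

2. Step 15. Protonation may ionise the allylic C–O bonds of the two prenyl ethers, or add HCl or methanol across their double bonds, at a rate comparable to acetal cleavage, above all for the slower 7-O-MOM group. Fallback from 21 to 22 without protic acid: TESOTf and 2,2'-bipyridyl in CH2Cl2 at 0 °C exchange each aryl MOM ether for a silyl ether under buffered aprotic conditions. This should give 8-methoxy-3-(prenyloxy)-2-[4-(prenyloxy)phenyl]-5,7-bis(triethylsilyloxy)-4H-chromen-4-one F5. The silyl ethers of F5 are then removed with Bu4NF buffered with AcOH in THF at 0 °C to give 22.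

3. Step 10. Hypochlorous acid formed during the chlorite oxidation may add to the prenyl double bond faster than the scavenger removes it, while the crowded, electron-rich aldehyde is oxidised only slowly. Fallback from 8 back to 14, with the oxidation moved before ring B and its alkene are attached: 8 is oxidised with NaClO2/NaH2PO4/2-methyl-2-butene to 2-hydroxy-3-methoxy-4,6-bis(methoxymethoxy)benzoic acid F3, which is kept cold and used at once. Acid 12 is converted with oxalyl chloride and catalytic DMF in CH2Cl2 at 0 °C into 4-(prenyloxy)benzoyl chloride F4. F3 is then O-acylated with F4 in pyridine/CH2Cl2 at 0 °C, followed by mild aqueous hydrolysis of any mixed anhydride, to give 14.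

**Further compounds**
F1 | step 12 | 8-methoxy-5,7-bis(methoxymethoxy)-2-[4-(prenyloxy)phenyl]-4H-chromen-4-one | COCOc1cc(OCOC)c2c(=O)cc(-c3ccc(OCC=C(C)C)cc3)oc2c1OC
F2 | step 12 | dimethyl {8-methoxy-5,7-bis(methoxymethoxy)-4-oxo-2-[4-(prenyloxy)phenyl]-4H-chromen-3-yl}boronate | COCOc1cc(OCOC)c2c(=O)c(B(OC)OC)c(-c3ccc(OCC=C(C)C)cc3)oc2c1OC
F3 | step 10 | 2-hydroxy-3-methoxy-4,6-bis(methoxymethoxy)benzoic acid | OC(=O)c1c(O)c(OC)c(OCOC)cc1OCOC
F4 | step 10 | 4-(prenyloxy)benzoyl chloride | O=C(Cl)c1ccc(OCC=C(C)C)cc1
F5 | step 15 | 8-methoxy-3-(prenyloxy)-2-[4-(prenyloxy)phenyl]-5,7-bis(triethylsilyloxy)-4H-chromen-4-one | CC[Si](CC)(CC)Oc1cc(O[Si](CC)(CC)CC)c2c(=O)c(OCC=C(C)C)c(-c3ccc(OCC=C(C)C)cc3)oc2c1OC
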